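**Assumption:** the SMILES is read as the trans-(2R,3S)-2,3-dihydrobenzofuran; substrates, intermediates and products carry numbers in forward-route order, while reagents appear by name and SMILES only.

## Retrosynthetic overview

1. Target ⇐ removal of four benzyl ethers and one silyl ether from a protected flavonol; the pyranone ring is closed last, by Algar–Flynn–Oyamada oxidative cyclisation of a 2'-hydroxychalcone.
2. Chalcone ⇐ intermolecular Claisen–Schmidt aldol condensation (key C–C bond, Cα–Cβ of the enone) between 4',6'-di-O-benzylphloroacetophenone (ring A) and a (2R,3S)-2-aryl-3-(silyloxymethyl)-2,3-dihydrobenzofuran-4-carbaldehyde.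
3. Aldehyde ⇐ 4-bromo-dihydrobenzofuran (Br/Li exchange, DMF); the dihydrofuran ring is closed first, by acid-mediated trans-selective cyclodehydration of a 1,2-diarylpropane-1,3-diol.
4. Diol ⇐ Evans syn-aldol of an (R)-4-benzyloxazolidinone arylacetimide with O-benzylvanillin (sets C3, and C2 in the matching sense), then LiBH4.
5. Arylacetic acid ⇐ aromatic Claisen rearrangement of the allyl ether of 2-(benzyloxy)-5-bromophenol, then Lemieux–Johnson and Pinnick oxidation.

## Route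

Step 1
Reactants: 1 2-(benzyloxy)phenol
Product: 2 2-(benzyloxy)phenyl acetate
Conditions: Ac2O, pyridine, DMAP (cat.), CH2Cl2, rt
Reagents that add atoms: acetic anhydride CC(=O)OC(C)=O
Why: O-acetylation (nucleophilic acyl transfer) turns the free phenol into a weak donor so that the benzyloxy group alone directs the following bromination.

Step 2
Reactants: 2 2-(benzyloxy)phenyl acetate
Product: 3 2-(benzyloxy)-5-bromophenyl acetate
Conditions: NBS, MeCN, rt, dark
Reagents that add atoms: N-bromosuccinimide O=C1CCC(=O)N1Br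
Why: Electrophilic aromatic bromination goes para to the strongly donating benzyloxy group (the acetoxy group is a much weaker director), as in the classical preparation of 5-bromoguaiacol.

Step 3
Reactants: 3 2-(benzyloxy)-5-bromophenyl acetate
Product: 4 2-(benzyloxy)-5-bromophenol
Conditions: K2CO3 (0.2 equiv), MeOH, rt
Reagents that add atoms: none
Why: Base-catalysed transesterification (methanolysis) of the aryl acetate frees the phenol without touching the benzyl ether or the aryl bromide.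

Step 4
Reactants: 4 2-(benzyloxy)-5-bromophenol
Product: 5 1-(benzyloxy)-4-bromo-2-(prop-2-en-1-yloxy)benzene
Conditions: allyl bromide, K2CO3, acetone, reflux
Reagents that add atoms: allyl bromide C=CCBr
Why: Williamson ether synthesis on the phenoxide with a reactive allylic halide.

Step 5
Reactants: 5 1-(benzyloxy)-4-bromo-2-(prop-2-en-1-yloxy)benzene
Product: 7 6-(benzyloxy)-3-bromo-2-(prop-2-en-1-yl)phenol, via ortho-dienone 6 (not isolated)
Conditions: PhNEt2, 190 °C
Reagents that add atoms: none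
Why: In this aromatic Claisen rearrangement ([3,3]-sigmatropic shift) the allyl group can only migrate to the single free ortho carbon, the one next to bromine, and the dienone then tautomerises to the phenol.

Step 6
Reactants: 7 6-(benzyloxy)-3-bromo-2-(prop-2-en-1-yl)phenol
Product: 8 1-(benzyloxy)-4-bromo-2-(methoxymethoxy)-3-(prop-2-en-1-yl)benzene
Conditions: NaH, MOMCl, THF/DMF, 0 °C → rt
Reagents that add atoms: chloromethyl methyl ether COCCl
Why: Williamson-type O-alkylation of the hindered sodium phenoxide installs a small acetal that survives the oxidations, the boron aldol and LiBH4 and is removed by the acid used for ring closure.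

Step 7
Reactants: 8 1-(benzyloxy)-4-bromo-2-(methoxymethoxy)-3-(prop-2-en-1-yl)benzene
Product: 10 2-[3-(benzyloxy)-6-bromo-2-(methoxymethoxy)phenyl]acetaldehyde, via vicinal diol 9 (not isolated)
Conditions: OsO4 (2 mol%), NaIO4 (4 equiv), 2,6-lutidine, 1,4-dioxane/H2O 3:1, rt
Reagents that add atoms: osmium tetroxide, OsO4, O=[Os](=O)(=O)=O (oxygen carrier); sodium periodate, NaIO4, [Na+].[O-]I(=O)(=O)=O (oxygen source)
Why: Lemieux–Johnson oxidation (catalytic dihydroxylation, then periodate glycol cleavage) shortens the terminal alkene by one carbon, with 2,6-lutidine suppressing over-oxidation; the aldehyde is used crude.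

Step 8
Reactants: 10 2-[3-(benzyloxy)-6-bromo-2-(methoxymethoxy)phenyl]acetaldehyde
Product: 11 2-[3-(benzyloxy)-6-bromo-2-(methoxymethoxy)phenyl]acetic acid
Conditions: NaClO2, NaH2PO4, 2-methyl-2-butene, t-BuOH/H2O, 0 °C → rt
Reagents that add atoms: sodium chlorite [Na+].[O-]Cl=O
Why: Pinnick oxidation converts the aldehyde selectively to the acid at pH about 4, where the MOM acetal is stable, while 2-methyl-2-butene traps HOCl before it can chlorinate the electron-rich arene.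

Step 9
Reactants: 11 2-[3-(benzyloxy)-6-bromo-2-(methoxymethoxy)phenyl]acetic acid; 12 (R)-4-benzyl-1,3-oxazolidin-2-one
Product: 14 (4R)-4-benzyl-3-{2-[3-(benzyloxy)-6-bromo-2-(methoxymethoxy)phenyl]acetyl}-1,3-oxazolidin-2-one, via mixed pivalic anhydride 13 (not isolated)
Conditions: PivCl, Et3N, THF, −20 °C; then LiCl, 12, −20 °C → rt
Reagents that add atoms: none
Why: N-acylation through the mixed anhydride works because the LiCl/Et3N-activated oxazolidinone attacks the arylacetyl carbonyl rather than the tert-butyl-shielded one, and no acid chloride is needed that would endanger the MOM group.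

Step 10
Reactants: 14 (4R)-4-benzyl-3-{2-[3-(benzyloxy)-6-bromo-2-(methoxymethoxy)phenyl]acetyl}-1,3-oxazolidin-2-one; 15 4-(benzyloxy)-3-methoxybenzaldehyde
Product: 18 (4R)-4-benzyl-3-{(2R,3R)-2-[3-(benzyloxy)-6-bromo-2-(methoxymethoxy)phenyl]-3-[4-(benzyloxy)-3-methoxyphenyl]-3-hydroxypropanoyl}-1,3-oxazolidin-2-one, via dibutylboron Z-enolate 16 (not isolated), via dibutylboron aldolate 17 (not isolated)
Conditions: Bu2BOTf (1.2 equiv), i-Pr2NEt (1.4 equiv), CH2Cl2, −78 → 0 °C; 15, −78 → 0 °C; then pH 7 phosphate buffer, MeOH, 30% H2O2, 0 °C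
Reagents that add atoms: none
Why: In this Evans syn-aldol the Z-boron enolate reacts through a closed Zimmerman–Traxler chair on the face away from the auxiliary benzyl group, so the (R)-auxiliary gives the (2R,3R)-syn adduct, whose α-carbon becomes C3 of the dihydrobenzofuran.

Step 11
Reactants: 18 (4R)-4-benzyl-3-{(2R,3R)-2-[3-(benzyloxy)-6-bromo-2-(methoxymethoxy)phenyl]-3-[4-(benzyloxy)-3-methoxyphenyl]-3-hydroxypropanoyl}-1,3-oxazolidin-2-one
Product: 19 (1R,2S)-2-[3-(benzyloxy)-6-bromo-2-(methoxymethoxy)phenyl]-1-[4-(benzyloxy)-3-methoxyphenyl]propane-1,3-diol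
Conditions: LiBH4 (2 equiv), MeOH (2 equiv), THF, 0 °C
Reagents that add atoms: none
Why: Reductive cleavage of the imide at the exocyclic carbonyl gives the primary alcohol and returns the auxiliary, making the α-centre non-epimerisable; its descriptor changes from R to S only through the CIP priorities.

Step 12
Reactants: 19 (1R,2S)-2-[3-(benzyloxy)-6-bromo-2-(methoxymethoxy)phenyl]-1-[4-(benzyloxy)-3-methoxyphenyl]propane-1,3-diol
Product: 21 [(2R,3S)-7-(benzyloxy)-2-[4-(benzyloxy)-3-methoxyphenyl]-4-bromo-2,3-dihydro-1-benzofuran-3-yl]methanol, via free phenol triol 20 (not isolated)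
Conditions: HCl (1.25 M in MeOH), THF, 40 °C
Reagents that add atoms: none
Why: Acid removes the MOM acetal and ionises the p-alkoxybenzylic alcohol, and SN1 cyclodehydration by the phenol closes the ring anti to the CH2OH group, so C2 (R) is fixed trans to the auxiliary-derived C3 (S), the same configuration the syn-aldol carbinol already had.

Step 13
Reactants: 21 [(2R,3S)-7-(benzyloxy)-2-[4-(benzyloxy)-3-methoxyphenyl]-4-bromo-2,3-dihydro-1-benzofuran-3-yl]methanol
Product: 22 {[(2R,3S)-7-(benzyloxy)-2-[4-(benzyloxy)-3-methoxyphenyl]-4-bromo-2,3-dihydro-1-benzofuran-3-yl]methoxy}tri(propan-2-yl)silane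
Conditions: TIPSCl, imidazole, DMF, rt
Reagents that add atoms: chlorotri(propan-2-yl)silane CC(C)[Si](Cl)(C(C)C)C(C)C
Why: Silylation of the primary alcohol gives an ether stable to n-BuLi, KOH and alkaline H2O2 and prevents lactol formation with the neighbouring aldehyde and oxa-Michael addition to the later enone.

Step 14
Reactants: 22 {[(2R,3S)-7-(benzyloxy)-2-[4-(benzyloxy)-3-methoxyphenyl]-4-bromo-2,3-dihydro-1-benzofuran-3-yl]methoxy}tri(propan-2-yl)silane
Product: 25 (2R,3S)-7-(benzyloxy)-2-[4-(benzyloxy)-3-methoxyphenyl]-3-{[tri(propan-2-yl)silyl]oxymethyl}-2,3-dihydro-1-benzofuran-4-carbaldehyde, via aryllithium 23 (not isolated), via lithium hemiaminal alkoxide 24 (not isolated)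
Conditions: n-BuLi (1.1 equiv), THF, −78 °C, 20 min; DMF (3 equiv), −78 → 0 °C; H2O
Reagents that add atoms: N,N-dimethylformamide CN(C)C=O
Why: Bromine–lithium exchange at −78 °C outruns any deprotonation, and formylation of the aryllithium with DMF (Bouveault-type) gives the aldehyde on aqueous collapse of the tetrahedral adduct without touching either stereocentre.

Step 15
Reactants: 26 1-(2,4,6-trihydroxyphenyl)ethan-1-one
Product: 27 1-[2,4-bis(benzyloxy)-6-hydroxyphenyl]ethan-1-one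
Conditions: BnBr (2.1 equiv), K2CO3 (2.2 equiv), DMF, rt
Reagents that add atoms: benzyl bromide BrCc1ccccc1
Why: Williamson benzylation stops at the dibenzyl ether because the remaining ortho-hydroxyl is hydrogen-bonded to the ketone and is the least nucleophilic.

Step 16
Reactants: 25 (2R,3S)-7-(benzyloxy)-2-[4-(benzyloxy)-3-methoxyphenyl]-3-{[tri(propan-2-yl)silyl]oxymethyl}-2,3-dihydro-1-benzofuran-4-carbaldehyde; 27 1-[2,4-bis(benzyloxy)-6-hydroxyphenyl]ethan-1-one
Product: 29 (2E)-1-[2,4-bis(benzyloxy)-6-hydroxyphenyl]-3-[(2R,3S)-7-(benzyloxy)-2-[4-(benzyloxy)-3-methoxyphenyl]-3-{[tri(propan-2-yl)silyl]oxymethyl}-2,3-dihydro-1-benzofuran-4-yl]prop-2-en-1-one, via aldol adduct 28 (not isolated)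
Conditions: KOH (50% aq., 10 equiv), EtOH/THF 2:1, rt, 36 h
Reagents that add atoms: none
Why: In this Claisen–Schmidt condensation (crossed aldol addition, then E1cB dehydration) the acetophenone enolate adds to the non-enolisable aldehyde, joining the two fragments at the key C–C bond and giving the E-enone; neither ring stereocentre is acidic under these conditions.

Step 17
Reactants: 29 (2E)-1-[2,4-bis(benzyloxy)-6-hydroxyphenyl]-3-[(2R,3S)-7-(benzyloxy)-2-[4-(benzyloxy)-3-methoxyphenyl]-3-{[tri(propan-2-yl)silyl]oxymethyl}-2,3-dihydro-1-benzofuran-4-yl]prop-2-en-1-one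
Product: 31 5,7-bis(benzyloxy)-2-[(2R,3S)-7-(benzyloxy)-2-[4-(benzyloxy)-3-methoxyphenyl]-3-{[tri(propan-2-yl)silyl]oxymethyl}-2,3-dihydro-1-benzofuran-4-yl]-3-hydroxy-4H-chromen-4-one, via dihydroflavonol 30 (not isolated)
Conditions: 30% H2O2, 2 M aq. NaOH, MeOH/THF 1:1, 0 °C → rt
Reagents that add atoms: hydrogen peroxide OO
Why: In the Algar–Flynn–Oyamada reaction the phenoxide closes onto the β-carbon while the α-carbon is hydroxylated by H2O2, and the dihydroflavonol is oxidised on to the flavonol; the para-alkoxy-substituted aryl group at the β-carbon favours this six-membered closure over aurone formation.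

Step 18
Reactants: 31 5,7-bis(benzyloxy)-2-[(2R,3S)-7-(benzyloxy)-2-[4-(benzyloxy)-3-methoxyphenyl]-3-{[tri(propan-2-yl)silyl]oxymethyl}-2,3-dihydro-1-benzofuran-4-yl]-3-hydroxy-4H-chromen-4-one
Product: 32 5,7-bis(benzyloxy)-2-[(2R,3S)-7-(benzyloxy)-2-[4-(benzyloxy)-3-methoxyphenyl]-3-(hydroxymethyl)-2,3-dihydro-1-benzofuran-4-yl]-3-hydroxy-4H-chromen-4-one
Conditions: TBAF (3 equiv), AcOH (3 equiv), THF, 0 °C → rt
Reagents that add atoms: none
Why: Fluoride-mediated desilylation, driven by the strong Si–F bond and buffered with acetic acid, frees the primary alcohol without affecting the benzyl ethers or the flavonol.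

Step 19
Reactants: 32 5,7-bis(benzyloxy)-2-[(2R,3S)-7-(benzyloxy)-2-[4-(benzyloxy)-3-methoxyphenyl]-3-(hydroxymethyl)-2,3-dihydro-1-benzofuran-4-yl]-3-hydroxy-4H-chromen-4-one
Product: 33 3,5,7-trihydroxy-2-[(2R,3S)-7-hydroxy-2-(4-hydroxy-3-methoxyphenyl)-3-(hydroxymethyl)-2,3-dihydro-1-benzofuran-4-yl]-4H-chromen-4-one
Conditions: H2 (1 atm), 10% Pd/C, THF/MeOH 1:1, rt, stopped at full conversion
Reagents that add atoms: none
Why: Catalytic hydrogenolysis cleaves the four O-benzyl aryl ethers under neutral conditions, where the flavonol double bond, the methyl ether and (if the reaction is stopped on time) the cyclic benzylic ether are left intact, so both stereocentres are preserved.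

## Compound list

1 | 2-(benzyloxy)phenol | Oc1ccccc1OCc1ccccc1 | starting material
2 | 2-(benzyloxy)phenyl acetate | CC(=O)Oc1ccccc1OCc1ccccc1 | intermediate
3 | 2-(benzyloxy)-5-bromophenyl acetate | CC(=O)Oc1cc(Br)ccc1OCc1ccccc1 | intermediate
4 | 2-(benzyloxy)-5-bromophenol | Oc1cc(Br)ccc1OCc1ccccc1 | intermediate
5 | 1-(benzyloxy)-4-bromo-2-(prop-2-en-1-yloxy)benzene | C=CCOc1cc(Br)ccc1OCc1ccccc1 | intermediate
6 | 2-(benzyloxy)-5-bromo-6-(prop-2-en-1-yl)cyclohexa-2,4-dien-1-one (racemic ortho-dienone, not isolated) | C=CCC1C(=O)C(OCc2ccccc2)=CC=C1Br | intermediate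
7 | 6-(benzyloxy)-3-bromo-2-(prop-2-en-1-yl)phenol | C=CCc1c(O)c(OCc2ccccc2)ccc1Br | intermediate
8 | 1-(benzyloxy)-4-bromo-2-(methoxymethoxy)-3-(prop-2-en-1-yl)benzene | C=CCc1c(OCOC)c(OCc2ccccc2)ccc1Br | intermediate
9 | 3-[3-(benzyloxy)-6-bromo-2-(methoxymethoxy)phenyl]propane-1,2-diol (racemic, not isolated) | OCC(O)Cc1c(OCOC)c(OCc2ccccc2)ccc1Br | intermediate
10 | 2-[3-(benzyloxy)-6-bromo-2-(methoxymethoxy)phenyl]acetaldehyde | O=CCc1c(OCOC)c(OCc2ccccc2)ccc1Br | intermediate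
11 | 2-[3-(benzyloxy)-6-bromo-2-(methoxymethoxy)phenyl]acetic acid | OC(=O)Cc1c(OCOC)c(OCc2ccccc2)ccc1Br | intermediate
12 | (R)-4-benzyl-1,3-oxazolidin-2-one | O=C1N[C@H](Cc2ccccc2)CO1 | starting material
13 | 2-[3-(benzyloxy)-6-bromo-2-(methoxymethoxy)phenyl]acetic pivalic anhydride (not isolated) | CC(C)(C)C(=O)OC(=O)Cc1c(OCOC)c(OCc2ccccc2)ccc1Br | intermediate
14 | (4R)-4-benzyl-3-{2-[3-(benzyloxy)-6-bromo-2-(methoxymethoxy)phenyl]acetyl}-1,3-oxazolidin-2-one | O=C(Cc1c(OCOC)c(OCc2ccccc2)ccc1Br)N1[C@H](Cc2ccccc2)COC1=O | intermediate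
15 | 4-(benzyloxy)-3-methoxybenzaldehyde (O-benzylvanillin) | COc1cc(C=O)ccc1OCc1ccccc1 | starting material
16 | dibutylboron (Z)-enolate of 14 (not isolated) | CCCCB(CCCC)O/C(=C\c1c(OCOC)c(OCc2ccccc2)ccc1Br)N1[C@H](Cc2ccccc2)COC1=O | intermediate
17 | O-dibutylboryl aldolate of 18, (2R,3R) (not isolated) | O=C([C@H](c1c(OCOC)c(OCc2ccccc2)ccc1Br)[C@@H](OB(CCCC)CCCC)c1ccc(OCc2ccccc2)c(OC)c1)N1[C@H](Cc2ccccc2)COC1=O | intermediate
18 | (4R)-4-benzyl-3-{(2R,3R)-2-[3-(benzyloxy)-6-bromo-2-(methoxymethoxy)phenyl]-3-[4-(benzyloxy)-3-methoxyphenyl]-3-hydroxypropanoyl}-1,3-oxazolidin-2-one | O=C([C@H](c1c(OCOC)c(OCc2ccccc2)ccc1Br)[C@@H](O)c1ccc(OCc2ccccc2)c(OC)c1)N1[C@H](Cc2ccccc2)COC1=O | intermediate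
19 | (1R,2S)-2-[3-(benzyloxy)-6-bromo-2-(methoxymethoxy)phenyl]-1-[4-(benzyloxy)-3-methoxyphenyl]propane-1,3-diol | OC[C@H](c1c(OCOC)c(OCc2ccccc2)ccc1Br)[C@@H](O)c1ccc(OCc2ccccc2)c(OC)c1 | intermediate
20 | (1R,2S)-2-[3-(benzyloxy)-6-bromo-2-hydroxyphenyl]-1-[4-(benzyloxy)-3-methoxyphenyl]propane-1,3-diol (not isolated) | OC[C@H](c1c(O)c(OCc2ccccc2)ccc1Br)[C@@H](O)c1ccc(OCc2ccccc2)c(OC)c1 | intermediate
21 | [(2R,3S)-7-(benzyloxy)-2-[4-(benzyloxy)-3-methoxyphenyl]-4-bromo-2,3-dihydro-1-benzofuran-3-yl]methanol (2,3-trans) | COc1cc([C@@H]2Oc3c(OCc4ccccc4)ccc(Br)c3[C@H]2CO)ccc1OCc1ccccc1 | intermediate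
22 | {[(2R,3S)-7-(benzyloxy)-2-[4-(benzyloxy)-3-methoxyphenyl]-4-bromo-2,3-dihydro-1-benzofuran-3-yl]methoxy}tri(propan-2-yl)silane | COc1cc([C@@H]2Oc3c(OCc4ccccc4)ccc(Br)c3[C@H]2CO[Si](C(C)C)(C(C)C)C(C)C)ccc1OCc1ccccc1 | intermediate
23 | 4-lithio analogue of 22 (aryllithium, not isolated) | COc1cc([C@@H]2Oc3c(OCc4ccccc4)ccc([Li])c3[C@H]2CO[Si](C(C)C)(C(C)C)C(C)C)ccc1OCc1ccccc1 | intermediate
24 | lithium (dimethylamino)(aryl)methanolate, the tetrahedral DMF adduct of 23 (both epimers at the new carbon, not isolated) | COc1cc([C@@H]2Oc3c(OCc4ccccc4)ccc(C(O[Li])N(C)C)c3[C@H]2CO[Si](C(C)C)(C(C)C)C(C)C)ccc1OCc1ccccc1 | intermediate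
25 | (2R,3S)-7-(benzyloxy)-2-[4-(benzyloxy)-3-methoxyphenyl]-3-{[tri(propan-2-yl)silyl]oxymethyl}-2,3-dihydro-1-benzofuran-4-carbaldehyde | COc1cc([C@@H]2Oc3c(OCc4ccccc4)ccc(C=O)c3[C@H]2CO[Si](C(C)C)(C(C)C)C(C)C)ccc1OCc1ccccc1 | intermediate
26 | 1-(2,4,6-trihydroxyphenyl)ethan-1-one (phloroacetophenone) | CC(=O)c1c(O)cc(O)cc1O | starting material
27 | 1-[2,4-bis(benzyloxy)-6-hydroxyphenyl]ethan-1-one | CC(=O)c1c(O)cc(OCc2ccccc2)cc1OCc1ccccc1 | intermediate
28 | 1-[2,4-bis(benzyloxy)-6-hydroxyphenyl]-3-hydroxy-3-[the (2R,3S)-dihydrobenzofuran-4-yl unit of 25]propan-1-one (both carbinol epimers, not isolated) | COc1cc([C@@H]2Oc3c(OCc4ccccc4)ccc(C(O)CC(=O)c4c(O)cc(OCc5ccccc5)cc4OCc4ccccc4)c3[C@H]2CO[Si](C(C)C)(C(C)C)C(C)C)ccc1OCc1ccccc1 | intermediate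
29 | (2E)-1-[2,4-bis(benzyloxy)-6-hydroxyphenyl]-3-[(2R,3S)-7-(benzyloxy)-2-[4-(benzyloxy)-3-methoxyphenyl]-3-{[tri(propan-2-yl)silyl]oxymethyl}-2,3-dihydro-1-benzofuran-4-yl]prop-2-en-1-one | COc1cc([C@@H]2Oc3c(OCc4ccccc4)ccc(/C=C/C(=O)c4c(O)cc(OCc5ccccc5)cc4OCc4ccccc4)c3[C@H]2CO[Si](C(C)C)(C(C)C)C(C)C)ccc1OCc1ccccc1 | intermediate
30 | trans-5,7-bis(benzyloxy)-3-hydroxy-2-[the (2R,3S)-dihydrobenzofuran-4-yl unit of 25]-2,3-dihydro-4H-chromen-4-one (both trans diastereomers, not isolated) | COc1cc([C@@H]2Oc3c(OCc4ccccc4)ccc(C4Oc5cc(OCc6ccccc6)cc(OCc6ccccc6)c5C(=O)C4O)c3[C@H]2CO[Si](C(C)C)(C(C)C)C(C)C)ccc1OCc1ccccc1 | intermediate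
31 | 5,7-bis(benzyloxy)-2-[(2R,3S)-7-(benzyloxy)-2-[4-(benzyloxy)-3-methoxyphenyl]-3-{[tri(propan-2-yl)silyl]oxymethyl}-2,3-dihydro-1-benzofuran-4-yl]-3-hydroxy-4H-chromen-4-one | COc1cc([C@@H]2Oc3c(OCc4ccccc4)ccc(-c4oc5cc(OCc6ccccc6)cc(OCc6ccccc6)c5c(=O)c4O)c3[C@H]2CO[Si](C(C)C)(C(C)C)C(C)C)ccc1OCc1ccccc1 | intermediate
32 | 5,7-bis(benzyloxy)-2-[(2R,3S)-7-(benzyloxy)-2-[4-(benzyloxy)-3-methoxyphenyl]-3-(hydroxymethyl)-2,3-dihydro-1-benzofuran-4-yl]-3-hydroxy-4H-chromen-4-one | COc1cc([C@@H]2Oc3c(OCc4ccccc4)ccc(-c4oc5cc(OCc6ccccc6)cc(OCc6ccccc6)c5c(=O)c4O)c3[C@H]2CO)ccc1OCc1ccccc1 | intermediate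
33 | 3,5,7-trihydroxy-2-[(2R,3S)-7-hydroxy-2-(4-hydroxy-3-methoxyphenyl)-3-(hydroxymethyl)-2,3-dihydro-1-benzofuran-4-yl]-4H-chromen-4-one (CNP0195987.1) | COc1cc([C@@H]2Oc3c(O)ccc(-c4oc5cc(O)cc(O)c5c(=O)c4O)c3[C@H]2CO)ccc1O | target

## Summary and fallbacks

Total step count: 19. Longest linear sequence: 18 steps (steps 1–14 and 16–19, from 1); step 15 is a one-step side branch.

**Step 10 (most likely to fail).** The arylacetyl group carries two ortho substituents, so boron enolisation or addition to the electron-rich aldehyde may be slow or poorly selective. The fallback gives up auxiliary control for a racemic ester aldol followed by resolution; it sets out from acid 11 and aldehyde 15 and comes back at alcohol 21. Acid 11 is esterified (MeI, K2CO3, DMF) to methyl 2-[3-(benzyloxy)-6-bromo-2-(methoxymethoxy)phenyl]acetate F1. Its small, reactive lithium enolate (LiN(i-Pr)2, THF, −78 °C) adds to 15 to give methyl 2-[3-(benzyloxy)-6-bromo-2-(methoxymethoxy)phenyl]-3-[4-(benzyloxy)-3-methoxyphenyl]-3-hydroxypropanoate F2 as a racemic syn/anti mixture. LiAlH4 (THF, 0 °C) reduces it to the racemic diol mixture F3. Methanolic HCl funnels both diastereomers through the common benzylic cation to the racemic trans-dihydrobenzofuran alcohol F4. Preparative HPLC on a chiral stationary phase (amylose tris(3,5-dimethylphenylcarbamate)) then delivers (2R,3S)-21.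

**Step 17.** The 6'-benzyloxy group and the ortho-substituted aryl group at the β-carbon can divert the oxidative cyclisation to an aurone. The fallback separates epoxidation from ring closure; it sets out from acetophenone 27 and aldehyde 25 and comes back at 32. Ketone 27 is protected (NaH, MOMCl, DMF) as 1-[2,4-bis(benzyloxy)-6-(methoxymethoxy)phenyl]ethan-1-one F5. Claisen–Schmidt condensation with 25 (KOH, EtOH/THF) gives the 2'-O-MOM chalcone F6, which cannot cyclise. Weitz–Scheffer epoxidation (H2O2, NaOH, MeOH/THF) gives the trans-epoxy ketone F7. Methanolic HCl (3 M, MeOH/THF, 50 °C) removes the MOM and silyl groups, and the freed phenol opens the epoxide at the benzylic carbon to give the trans-dihydroflavonol F8. Base-mediated dehydrogenation (aerated methanolic KOH, or alkaline H2O2, rt) then gives flavonol 32.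

**Step 19.** Prolonged hydrogenation can cleave the benzylic C2–O bond of the dihydrobenzofuran. The fallback replaces reduction by Lewis-acid dealkylation; it sets out from 32 and comes back at target 33, making no new compound (none F0). Compound 32 is treated with BCl3 (1 M in CH2Cl2, 6 equiv) and pentamethylbenzene (8 equiv) in CH2Cl2 at −78 °C and quenched with MeOH; the benzyl cations are trapped by pentamethylbenzene and the aryl methyl ether survives at this temperature.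

## Further compounds

F1 | step 10 | methyl 2-[3-(benzyloxy)-6-bromo-2-(methoxymethoxy)phenyl]acetate | COC(=O)Cc1c(OCOC)c(OCc2ccccc2)ccc1Br
F2 | step 10 | methyl 2-[3-(benzyloxy)-6-bromo-2-(methoxymethoxy)phenyl]-3-[4-(benzyloxy)-3-methoxyphenyl]-3-hydroxypropanoate (racemic, syn/anti mixture) | COC(=O)C(c1c(OCOC)c(OCc2ccccc2)ccc1Br)C(O)c1ccc(OCc2ccccc2)c(OC)c1
F3 | step 10 | 2-[3-(benzyloxy)-6-bromo-2-(methoxymethoxy)phenyl]-1-[4-(benzyloxy)-3-methoxyphenyl]propane-1,3-diol (racemic, diastereomer mixture) | OCC(c1c(OCOC)c(OCc2ccccc2)ccc1Br)C(O)c1ccc(OCc2ccccc2)c(OC)c1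
F4 | step 10 | racemic trans-[7-(benzyloxy)-2-[4-(benzyloxy)-3-methoxyphenyl]-4-bromo-2,3-dihydro-1-benzofuran-3-yl]methanol, 1:1 mixture of (2R,3S) and (2S,3R) | COc1cc([C@@H]2Oc3c(OCc4ccccc4)ccc(Br)c3[C@H]2CO)ccc1OCc1ccccc1.COc1cc([C@H]2Oc3c(OCc4ccccc4)ccc(Br)c3[C@@H]2CO)ccc1OCc1ccccc1
F5 | step 17 | 1-[2,4-bis(benzyloxy)-6-(methoxymethoxy)phenyl]ethan-1-one | CC(=O)c1c(OCOC)cc(OCc2ccccc2)cc1OCc1ccccc1
F6 | step 17 | (2E)-1-[2,4-bis(benzyloxy)-6-(methoxymethoxy)phenyl]-3-[(2R,3S)-7-(benzyloxy)-2-[4-(benzyloxy)-3-methoxyphenyl]-3-{[tri(propan-2-yl)silyl]oxymethyl}-2,3-dihydro-1-benzofuran-4-yl]prop-2-en-1-one | COc1cc([C@@H]2Oc3c(OCc4ccccc4)ccc(/C=C/C(=O)c4c(OCOC)cc(OCc5ccccc5)cc4OCc4ccccc4)c3[C@H]2CO[Si](C(C)C)(C(C)C)C(C)C)ccc1OCc1ccccc1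
F7 | step 17 | trans-2,3-epoxy ketone of F6 (both epoxide diastereomers) | COc1cc([C@@H]2Oc3c(OCc4ccccc4)ccc(C4OC4C(=O)c4c(OCOC)cc(OCc5ccccc5)cc4OCc4ccccc4)c3[C@H]2CO[Si](C(C)C)(C(C)C)C(C)C)ccc1OCc1ccccc1
F8 | step 17 | trans-5,7-bis(benzyloxy)-2-[(2R,3S)-7-(benzyloxy)-2-[4-(benzyloxy)-3-methoxyphenyl]-3-(hydroxymethyl)-2,3-dihydro-1-benzofuran-4-yl]-3-hydroxy-2,3-dihydro-4H-chromen-4-one (both trans diastereomers) | COc1cc([C@@H]2Oc3c(OCc4ccccc4)ccc(C4Oc5cc(OCc6ccccc6)cc(OCc6ccccc6)c5C(=O)C4O)c3[C@H]2CO)ccc1OCc1ccccc1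
F0 | step 19 | none | none
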